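The route rests on cutting the 3,7-dioxabicyclo[3.3.0]octane core at C5–C6 and O7–C8. At the dione oxidation level C5 is the α-carbon of a lactone and C8, on the adjacent bridgehead C1, is an ester carbon. O-Benzylsyringaldehyde can therefore be inserted between them: one aldol–translactonisation closes the ring holding O7 and sets C5 and C6. Keeping C8 as the methyl ester and C4 as the lactone makes C5 the preferred site of enolisation. The precursor is a single-enantiomer methyl trans-2-aryl-5-oxooxolane-3-carboxylate from an Evans syn aldol. Its aryl group is the protected 2,3-cis-dihydrobenzofuran, made by an enantioselective dirhodium-catalysed C–H insertion.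

Key step: step 13

Assumption: Rh2(R-PTTL)4 is taken to deliver the (2S,3R) enantiomer of cis ester 7, by analogy with simpler 2-(benzyloxy)phenyl diazoacetates under the (S)-catalyst; if the sense proves opposite, Rh2(S-PTTL)4 is used and nothing else changes.

Numbering: furofuran atoms are numbered as in 3,7-dioxabicyclo[3.3.0]octane (bridgeheads C1 and C5; aryl-bearing C2 and C6; O3–C4 and O7–C8). The target as drawn has a 2,3-cis dihydrobenzofuran (2S,3S) and a (1R,2S,5R,6S) furofuran with both aryl groups exo.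

Abbreviations: Ar1 = (2S,3S)-2-[4-(benzyloxy)-3-methoxyphenyl]-3-{[(tert-butyldimethylsilyl)oxy]methyl}-7-methoxy-2,3-dihydro-1-benzofuran-5-yl; Ar2 = 4-(benzyloxy)-3,5-dimethoxyphenyl.

Step 1
Reactants: 1 4-bromo-2-methoxyphenol
Product: 2 4-bromo-2-iodo-6-methoxyphenol
Conditions: I2, NaHCO3, THF–H2O, 0 °C → rt
Reagents that add atoms: iodine, II
Why: Electrophilic aromatic iodination of the phenol; with the para position blocked by bromine, iodine should enter the free position ortho to the hydroxyl, as in the iodination of vanillin.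

Step 2
Reactants: 2 4-bromo-2-iodo-6-methoxyphenol; 3 [4-(benzyloxy)-3-methoxyphenyl]methanol
Product: 4 2-{[4-(benzyloxy)-3-methoxyphenyl]methoxy}-5-bromo-1-iodo-3-methoxybenzene
Conditions: PPh3, DIAD, THF, 0 °C → rt
Reagents that add atoms: none
Why: Mitsunobu etherification of an acidic phenol with a primary benzylic alcohol; no stereocentre is involved.

Step 3
Reactants: 4 2-{[4-(benzyloxy)-3-methoxyphenyl]methoxy}-5-bromo-1-iodo-3-methoxybenzene
Product: 5 methyl 2-(2-{[4-(benzyloxy)-3-methoxyphenyl]methoxy}-5-bromo-3-methoxyphenyl)acetate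
Conditions: Zn (TMSCl-activated), BrCH2CO2Me, THF, 40 °C; then 4, Pd(PPh3)4 (5 mol %), THF–DMPU, 50 °C
Reagents that add atoms: methyl bromoacetate (as its zinc reagent), COC(=O)CBr
Why: Negishi-type cross-coupling of the Reformatsky reagent; oxidative addition of zerovalent palladium to the C–I bond is much faster than to the C–Br bond, so the bromide should be kept for step 8.

Step 4
Reactants: 5 methyl 2-(2-{[4-(benzyloxy)-3-methoxyphenyl]methoxy}-5-bromo-3-methoxyphenyl)acetate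
Product: 6 methyl 2-(2-{[4-(benzyloxy)-3-methoxyphenyl]methoxy}-5-bromo-3-methoxyphenyl)-2-diazoacetate
Conditions: p-ABSA, DBU, MeCN, 0 °C → rt
Reagents that add atoms: 4-acetamidobenzenesulfonyl azide (p-ABSA), CC(=O)Nc1ccc(cc1)S(=O)(=O)N=[N+]=[N-]
Why: Regitz diazo transfer to the benzylic, ester-activated methylene.

Step 5
Reactants: 6 methyl 2-(2-{[4-(benzyloxy)-3-methoxyphenyl]methoxy}-5-bromo-3-methoxyphenyl)-2-diazoacetate
Product: 7 methyl (2S,3R)-2-[4-(benzyloxy)-3-methoxyphenyl]-5-bromo-7-methoxy-2,3-dihydro-1-benzofuran-3-carboxylate (2,3-cis)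
Conditions: Rh2(R-PTTL)4 (dirhodium tetrakis[N-phthaloyl-(R)-tert-leucinate], 1 mol %), toluene, −60 °C, slow addition of 6
Reagents that add atoms: none
Why: Enantioselective intramolecular 1,5 C–H insertion of a donor/acceptor diazo ester under dirhodium carboxylate catalysis: the carbene carbon inserts into the electron-rich benzylic ether C–H bond and forms C2–C3 with the kinetic 2,3-cis geometry expected for phthaloyl-amino-acid ligands, the chiral ligand sphere choosing the enantiotopic C–H bond and thereby both centres.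

Step 6
Reactants: 7 methyl (2S,3R)-2-[4-(benzyloxy)-3-methoxyphenyl]-5-bromo-7-methoxy-2,3-dihydro-1-benzofuran-3-carboxylate
Product: 8 [(2S,3S)-2-[4-(benzyloxy)-3-methoxyphenyl]-5-bromo-7-methoxy-2,3-dihydro-1-benzofuran-3-yl]methanol (2,3-cis)
Conditions: i-Bu2AlH, CH2Cl2, −78 → 0 °C; aq. potassium sodium tartrate
Reagents that add atoms: none
Why: Ester reduction with a non-basic aluminium hydride, so the epimerisable C3 centre next to the ester should not be touched before the carbonyl is gone.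

Step 7
Reactants: 8 [(2S,3S)-2-[4-(benzyloxy)-3-methoxyphenyl]-5-bromo-7-methoxy-2,3-dihydro-1-benzofuran-3-yl]methanol
Product: 9 tert-butyl{[(2S,3S)-2-[4-(benzyloxy)-3-methoxyphenyl]-5-bromo-7-methoxy-2,3-dihydro-1-benzofuran-3-yl]methoxy}dimethylsilane
Conditions: TBSCl, imidazole, CH2Cl2, rt
Reagents that add atoms: tert-butyldimethylsilyl chloride, CC(C)(C)[Si](C)(C)Cl
Why: Silyl ether formation at the primary alcohol; a silyl group is chosen so that the last step has to cleave only the fast-reacting aryl benzyl ethers.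

Step 8
Reactants: 9 tert-butyl{[(2S,3S)-2-[4-(benzyloxy)-3-methoxyphenyl]-5-bromo-7-methoxy-2,3-dihydro-1-benzofuran-3-yl]methoxy}dimethylsilane
Product: 11 (2S,3S)-2-[4-(benzyloxy)-3-methoxyphenyl]-3-{[(tert-butyldimethylsilyl)oxy]methyl}-7-methoxy-2,3-dihydro-1-benzofuran-5-carbaldehyde, via aryllithium 10 (not isolated)
Conditions: n-BuLi, THF, −78 °C; DMF, −78 → 0 °C; aq. NH4Cl
Reagents that add atoms: N,N-dimethylformamide, CN(C)C=O
Why: Bromine–lithium exchange followed by formylation with DMF (Bouveault-type); no acidic C–H should compete at −78 °C.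

Step 9
Reactants: 12 (S)-4-benzyl-1,3-oxazolidin-2-one; 13 methyl 4-chloro-4-oxobutanoate
Product: 15 methyl 4-[(4S)-4-benzyl-2-oxo-1,3-oxazolidin-3-yl]-4-oxobutanoate, via lithiated oxazolidinone 14 (not isolated)
Conditions: n-BuLi, THF, −78 °C; 13, −78 → 0 °C
Reagents that add atoms: none
Why: N-Acylation of the lithiated oxazolidinone with the acid chloride (Evans imide formation).

Step 10
Reactants: 15 methyl 4-[(4S)-4-benzyl-2-oxo-1,3-oxazolidin-3-yl]-4-oxobutanoate; 11 (2S,3S)-2-[4-(benzyloxy)-3-methoxyphenyl]-3-{[(tert-butyldimethylsilyl)oxy]methyl}-7-methoxy-2,3-dihydro-1-benzofuran-5-carbaldehyde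
Product: 18 (4S)-4-benzyl-3-{[(2S,3S)-2-Ar1-5-oxooxolan-3-yl]carbonyl}-1,3-oxazolidin-2-one (2,3-trans lactone), via boron Z-enolate 16 (not isolated), via syn-aldol hydroxy ester 17 (not isolated)
Conditions: Bu2BOTf, i-Pr2NEt, CH2Cl2, −78 → 0 °C; 11, −78 → 0 °C; pH 7 buffer (NaH2PO4/Na2HPO4), MeOH, 30% H2O2, 0 °C; then PPTS (cat.), CH2Cl2, rt
Reagents that add atoms: none
Why: Evans syn aldol: the Z boron enolate should react through a closed chair transition state on the face away from the benzyl group of the (S)-auxiliary, which sets both new centres as (3S,4S), and the benzylic hydroxyl then closes the γ-lactone on the methyl ester (transesterification), a syn aldol giving the 2,3-trans lactone.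

Step 11
Reactants: 18 (4S)-4-benzyl-3-{[(2S,3S)-2-Ar1-5-oxooxolan-3-yl]carbonyl}-1,3-oxazolidin-2-one
Product: 20 (2S,3S)-2-Ar1-5-oxooxolane-3-carboxylic acid, via peroxy acid 19 (not isolated)
Conditions: LiOH, 30% H2O2, THF–H2O, 0 °C; aq. Na2SO3; 1 M HCl to pH 3
Reagents that add atoms: hydrogen peroxide (as LiOOH), OO
Why: Hydroperoxide cleavage of the exocyclic imide carbonyl (LiOOH protocol for acyl oxazolidinones), which should spare the stereocentres; any lactone opened by base recloses on acidification.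

Step 12
Reactants: 20 (2S,3S)-2-Ar1-5-oxooxolane-3-carboxylic acid
Product: 21 methyl (2S,3S)-2-Ar1-5-oxooxolane-3-carboxylate
Conditions: TMSCHN2, toluene–MeOH, 0 °C
Reagents that add atoms: (trimethylsilyl)diazomethane, C[Si](C)(C)C=[N+]=[N-]
Why: Methyl ester formation with a diazoalkane under neutral conditions, which avoids base at the epimerisable carbon next to the carboxyl group.

Step 13
Reactants: 21 methyl (2S,3S)-2-Ar1-5-oxooxolane-3-carboxylate; 22 4-(benzyloxy)-3,5-dimethoxybenzaldehyde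
Product: 25 (1S,2S,5S,6S)-2-Ar1-6-Ar2-3,7-dioxabicyclo[3.3.0]octane-4,8-dione (cis-fused; both aryl groups exo), via lithium enolate 23 (not isolated), via cis-aldolate 24 (not isolated)
Conditions: LiN(SiMe3)2 (1.05 equiv), THF, −78 °C; 22, −78 → −20 °C; aq. NH4Cl
Reagents that add atoms: none
Why: LiN(SiMe3)2 removes a proton from C5 (oxolane C4), the lactone α-methylene, and enolate 23 adds to aldehyde 22 to form C5–C6; the C6 alkoxide of 24 then attacks the C8 methyl ester on C1 and expels methoxide, which forms O7–C8 by acyl substitution (5-exo-trig) and so closes the second γ-lactone ring C1–C5–C6–O7–C8. The closest known reaction type is the aldol–lactonisation of succinate and paraconic ester enolates with aryl aldehydes (Stobbe-type), here stopped at the bis-lactone. C5 is controlled by ring strain: only the aldolate whose new substituent is cis to the C1 ester can lactonise, since a trans-fused bicyclo[3.3.0] dilactone is out of reach, while addition to the other face is reversible and feeds back through retro-aldol. C6 is controlled in the lactonisation, where Ar2 should take the convex (exo) side, away from the first lactone ring. The step needs enolisation at C5 and not at the C1–H next to the ester; the substrate secures this because the lactone α-CH2 is both more acidic and less hindered than the tertiary ester α-CH, and Ar1 at C2, already trans to the ester, is not touched, so all four contiguous furofuran centres stand after this step.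

Step 14
Reactants: 25 (1S,2S,5S,6S)-2-Ar1-6-Ar2-3,7-dioxabicyclo[3.3.0]octane-4,8-dione
Product: 26 (1S,2R,3R,4S)-1-Ar1-4-Ar2-2,3-bis(hydroxymethyl)butane-1,4-diol
Conditions: LiAlH4, THF, 0 °C → rt; aq. NaOH work-up
Reagents that add atoms: none
Why: Hydride reduction of both lactones to 1,4-diol units; no stereocentre is affected and no acid is used, which protects the cis-dihydrobenzofuran.

Step 15
Reactants: 26 (1S,2R,3R,4S)-1-Ar1-4-Ar2-2,3-bis(hydroxymethyl)butane-1,4-diol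
Product: 28 (1R,2S,5R,6S)-2-Ar1-6-Ar2-3,7-dioxabicyclo[3.3.0]octane, via bis-mesylate 27 (not isolated)
Conditions: MsCl (2.2 equiv), pyridine, 0 °C, then rt
Reagents that add atoms: none
Why: Selective sulfonylation of the two primary hydroxyls followed by double 5-exo-tet Williamson-type ether closure by the benzylic hydroxyls; substitution occurs only at primary carbons, so all stereocentres should be retained.

Step 16
Reactants: 28 (1R,2S,5R,6S)-2-Ar1-6-Ar2-3,7-dioxabicyclo[3.3.0]octane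
Product: 29 [(2S,3S)-2-[4-(benzyloxy)-3-methoxyphenyl]-5-[(1R,2S,5R,6S)-6-Ar2-3,7-dioxabicyclo[3.3.0]octan-2-yl]-7-methoxy-2,3-dihydro-1-benzofuran-3-yl]methanol
Conditions: Bu4NF, THF, 0 °C → rt
Reagents that add atoms: none
Why: Fluoride-mediated cleavage of the silyl ether; the phenols are still benzylated, so no phenoxide can open the benzylic ether rings.

Step 17
Reactants: 29 [(2S,3S)-2-[4-(benzyloxy)-3-methoxyphenyl]-5-[(1R,2S,5R,6S)-6-Ar2-3,7-dioxabicyclo[3.3.0]octan-2-yl]-7-methoxy-2,3-dihydro-1-benzofuran-3-yl]methanol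
Product: 30 [(2S,3S)-2-(4-hydroxy-3-methoxyphenyl)-5-[(1R,2S,5R,6S)-6-(4-hydroxy-3,5-dimethoxyphenyl)-3,7-dioxabicyclo[3.3.0]octan-2-yl]-7-methoxy-2,3-dihydro-1-benzofuran-3-yl]methanol (CNP0126146.1)
Conditions: H2 (1 atm), 10% Pd/C, EtOAc–MeOH, rt, stopped at full conversion
Reagents that add atoms: none
Why: Catalytic hydrogenolysis of the two aryl benzyl ethers, which should be cleaved well before the ring benzylic C–O bonds under neutral conditions at short reaction time.

Compound list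
1 | 4-bromo-2-methoxyphenol | COc1cc(Br)ccc1O | starting material
2 | 4-bromo-2-iodo-6-methoxyphenol | COc1cc(Br)cc(I)c1O | intermediate
3 | [4-(benzyloxy)-3-methoxyphenyl]methanol | COc1cc(CO)ccc1OCc1ccccc1 | starting material
4 | 2-{[4-(benzyloxy)-3-methoxyphenyl]methoxy}-5-bromo-1-iodo-3-methoxybenzene | COc1cc(COc2c(I)cc(Br)cc2OC)ccc1OCc1ccccc1 | intermediate
5 | methyl 2-(2-{[4-(benzyloxy)-3-methoxyphenyl]methoxy}-5-bromo-3-methoxyphenyl)acetate | COC(=O)Cc1cc(Br)cc(OC)c1OCc1ccc(OCc2ccccc2)c(OC)c1 | intermediate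
6 | methyl 2-(2-{[4-(benzyloxy)-3-methoxyphenyl]methoxy}-5-bromo-3-methoxyphenyl)-2-diazoacetate | COC(=O)C(=[N+]=[N-])c1cc(Br)cc(OC)c1OCc1ccc(OCc2ccccc2)c(OC)c1 | intermediate
7 | methyl (2S,3R)-2-[4-(benzyloxy)-3-methoxyphenyl]-5-bromo-7-methoxy-2,3-dihydro-1-benzofuran-3-carboxylate (2,3-cis) | COc1cc([C@H]2Oc3c(OC)cc(Br)cc3[C@H]2C(=O)OC)ccc1OCc1ccccc1 | intermediate
8 | [(2S,3S)-2-[4-(benzyloxy)-3-methoxyphenyl]-5-bromo-7-methoxy-2,3-dihydro-1-benzofuran-3-yl]methanol (2,3-cis) | COc1cc([C@H]2Oc3c(OC)cc(Br)cc3[C@H]2CO)ccc1OCc1ccccc1 | intermediate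
9 | tert-butyl{[(2S,3S)-2-[4-(benzyloxy)-3-methoxyphenyl]-5-bromo-7-methoxy-2,3-dihydro-1-benzofuran-3-yl]methoxy}dimethylsilane | COc1cc([C@H]2Oc3c(OC)cc(Br)cc3[C@H]2CO[Si](C)(C)C(C)(C)C)ccc1OCc1ccccc1 | intermediate
10 | aryllithium from 9 (lithium in place of bromine at C5; formed in the flask) | COc1cc([C@H]2Oc3c(OC)cc([Li])cc3[C@H]2CO[Si](C)(C)C(C)(C)C)ccc1OCc1ccccc1 | intermediate
11 | (2S,3S)-2-[4-(benzyloxy)-3-methoxyphenyl]-3-{[(tert-butyldimethylsilyl)oxy]methyl}-7-methoxy-2,3-dihydro-1-benzofuran-5-carbaldehyde (Ar1–CHO) | COc1cc([C@H]2Oc3c(OC)cc(C=O)cc3[C@H]2CO[Si](C)(C)C(C)(C)C)ccc1OCc1ccccc1 | intermediate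
12 | (S)-4-benzyl-1,3-oxazolidin-2-one | O=C1N[C@@H](Cc2ccccc2)CO1 | starting material
13 | methyl 4-chloro-4-oxobutanoate | COC(=O)CCC(Cl)=O | starting material
14 | N-lithio derivative of 12 (formed in the flask) | [Li]N1[C@@H](Cc2ccccc2)COC1=O | intermediate
15 | methyl 4-[(4S)-4-benzyl-2-oxo-1,3-oxazolidin-3-yl]-4-oxobutanoate | COC(=O)CCC(=O)N1[C@@H](Cc2ccccc2)COC1=O | intermediate
16 | methyl (3Z)-4-[(4S)-4-benzyl-2-oxo-1,3-oxazolidin-3-yl]-4-[(dibutylboranyl)oxy]but-3-enoate (boron Z-enolate of 15; formed in the flask) | CCCCB(CCCC)O/C(=C\CC(=O)OC)N1[C@@H](Cc2ccccc2)COC1=O | intermediate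
17 | methyl (3S,4S)-4-Ar1-3-{[(4S)-4-benzyl-2-oxo-1,3-oxazolidin-3-yl]carbonyl}-4-hydroxybutanoate (syn aldol adduct; formed in the flask) | COc1cc([C@H]2Oc3c(OC)cc([C@@H](O)[C@H](CC(=O)OC)C(=O)N4[C@@H](Cc5ccccc5)COC4=O)cc3[C@H]2CO[Si](C)(C)C(C)(C)C)ccc1OCc1ccccc1 | intermediate
18 | (4S)-4-benzyl-3-{[(2S,3S)-2-Ar1-5-oxooxolan-3-yl]carbonyl}-1,3-oxazolidin-2-one (2,3-trans lactone) | COc1cc([C@H]2Oc3c(OC)cc([C@H]4OC(=O)C[C@@H]4C(=O)N4[C@@H](Cc5ccccc5)COC4=O)cc3[C@H]2CO[Si](C)(C)C(C)(C)C)ccc1OCc1ccccc1 | intermediate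
19 | (2S,3S)-2-Ar1-5-oxooxolane-3-carboperoxoic acid (formed in the flask) | COc1cc([C@H]2Oc3c(OC)cc([C@H]4OC(=O)C[C@@H]4C(=O)OO)cc3[C@H]2CO[Si](C)(C)C(C)(C)C)ccc1OCc1ccccc1 | intermediate
20 | (2S,3S)-2-Ar1-5-oxooxolane-3-carboxylic acid (2,3-trans) | COc1cc([C@H]2Oc3c(OC)cc([C@H]4OC(=O)C[C@@H]4C(=O)O)cc3[C@H]2CO[Si](C)(C)C(C)(C)C)ccc1OCc1ccccc1 | intermediate
21 | methyl (2S,3S)-2-Ar1-5-oxooxolane-3-carboxylate (2,3-trans; precursor of the key step) | COc1cc([C@H]2Oc3c(OC)cc([C@H]4OC(=O)C[C@@H]4C(=O)OC)cc3[C@H]2CO[Si](C)(C)C(C)(C)C)ccc1OCc1ccccc1 | intermediate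
22 | 4-(benzyloxy)-3,5-dimethoxybenzaldehyde (Ar2–CHO) | COc1cc(C=O)cc(OC)c1OCc1ccccc1 | starting material
23 | lithium enolate of 21 at oxolane C4–C5 (furofuran C5; formed in the flask) | COc1cc([C@H]2Oc3c(OC)cc([C@H]4OC(O[Li])=C[C@@H]4C(=O)OC)cc3[C@H]2CO[Si](C)(C)C(C)(C)C)ccc1OCc1ccccc1 | intermediate
24 | lithium alkoxide of methyl (2S,3S,4S)-2-Ar1-4-[(S)-Ar2(hydroxy)methyl]-5-oxooxolane-3-carboxylate (new substituent cis to the ester; formed in the flask) | COc1cc([C@H]2Oc3c(OC)cc([C@H]4OC(=O)[C@H]([C@H](O[Li])c5cc(OC)c(OCc6ccccc6)c(OC)c5)[C@@H]4C(=O)OC)cc3[C@H]2CO[Si](C)(C)C(C)(C)C)ccc1OCc1ccccc1 | intermediate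
25 | (1S,2S,5S,6S)-2-Ar1-6-Ar2-3,7-dioxabicyclo[3.3.0]octane-4,8-dione (cis-fused; both aryl groups exo) | COc1cc([C@H]2Oc3c(OC)cc([C@H]4OC(=O)[C@H]5[C@@H]4C(=O)O[C@@H]5c4cc(OC)c(OCc5ccccc5)c(OC)c4)cc3[C@H]2CO[Si](C)(C)C(C)(C)C)ccc1OCc1ccccc1 | intermediate
26 | (1S,2R,3R,4S)-1-Ar1-4-Ar2-2,3-bis(hydroxymethyl)butane-1,4-diol | COc1cc([C@H]2Oc3c(OC)cc([C@@H](O)[C@@H](CO)[C@H](CO)[C@H](O)c4cc(OC)c(OCc5ccccc5)c(OC)c4)cc3[C@H]2CO[Si](C)(C)C(C)(C)C)ccc1OCc1ccccc1 | intermediate
27 | bis(methanesulfonate) of the two primary hydroxyls of 26 (formed in the flask) | COc1cc([C@H]2Oc3c(OC)cc([C@@H](O)[C@@H](COS(C)(=O)=O)[C@H](COS(C)(=O)=O)[C@H](O)c4cc(OC)c(OCc5ccccc5)c(OC)c4)cc3[C@H]2CO[Si](C)(C)C(C)(C)C)ccc1OCc1ccccc1 | intermediate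
28 | (1R,2S,5R,6S)-2-Ar1-6-Ar2-3,7-dioxabicyclo[3.3.0]octane | COc1cc([C@H]2Oc3c(OC)cc([C@H]4OC[C@H]5[C@@H]4CO[C@@H]5c4cc(OC)c(OCc5ccccc5)c(OC)c4)cc3[C@H]2CO[Si](C)(C)C(C)(C)C)ccc1OCc1ccccc1 | intermediate
29 | [(2S,3S)-2-[4-(benzyloxy)-3-methoxyphenyl]-5-[(1R,2S,5R,6S)-6-Ar2-3,7-dioxabicyclo[3.3.0]octan-2-yl]-7-methoxy-2,3-dihydro-1-benzofuran-3-yl]methanol | COc1cc([C@H]2Oc3c(OC)cc([C@H]4OC[C@H]5[C@@H]4CO[C@@H]5c4cc(OC)c(OCc5ccccc5)c(OC)c4)cc3[C@H]2CO)ccc1OCc1ccccc1 | intermediate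
30 | [(2S,3S)-2-(4-hydroxy-3-methoxyphenyl)-5-[(1R,2S,5R,6S)-6-(4-hydroxy-3,5-dimethoxyphenyl)-3,7-dioxabicyclo[3.3.0]octan-2-yl]-7-methoxy-2,3-dihydro-1-benzofuran-3-yl]methanol (CNP0126146.1) | COc1cc([C@H]2Oc3c(OC)cc([C@H]4OC[C@H]5[C@@H]4CO[C@@H]5c4cc(OC)c(O)c(OC)c4)cc3[C@H]2CO)ccc1O | target

Total step count: 17. Longest linear sequence: 16 steps (steps 1–8 and 10–17; step 9 is the one-step branch to imide 15).

Steps most likely to fail

Step 13. What may go wrong: deprotonation at C1 in competition with C5, followed by β-elimination of the lactone carboxylate (ring opening) or loss of the trans C1/C2 relationship; or an aldol equilibrium that does not drain through the cis aldolate, so that the cascade stops before lactonisation.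

Step 5. What may go wrong: insufficient discrimination between the enantiotopic C–H bonds by the catalyst (the 7-methoxy group next to the ether oxygen is an untested influence), or erosion of the cis geometry through epimerisation at C3. A small amount of the wrong enantiomer is tolerable, because it ends as a diastereomer of 18 and can be removed there. The fallback replaces catalyst control by auxiliary control and an SN2 ring closure; it sets out from phenol 2 and comes back at 9, bypassing steps 2–7.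
- Allyl bromide and K2CO3 (DMF) give 5-bromo-1-iodo-3-methoxy-2-(prop-2-enyloxy)benzene F1.
- Negishi coupling as in step 3 gives methyl 2-[5-bromo-3-methoxy-2-(prop-2-enyloxy)phenyl]acetate F2.
- LiOH (THF–H2O) gives 2-[5-bromo-3-methoxy-2-(prop-2-enyloxy)phenyl]acetic acid F3.
- Pivaloyl chloride/Et3N, then lithiated (R)-4-benzyl-1,3-oxazolidin-2-one, give (4R)-4-benzyl-3-{2-[5-bromo-3-methoxy-2-(prop-2-enyloxy)phenyl]acetyl}-1,3-oxazolidin-2-one F4.
- A Bu2BOTf/i-Pr2NEt Evans syn aldol with 4-(benzyloxy)-3-methoxybenzaldehyde should give (4R)-4-benzyl-3-{(2R,3R)-3-[4-(benzyloxy)-3-methoxyphenyl]-2-[5-bromo-3-methoxy-2-(prop-2-enyloxy)phenyl]-3-hydroxypropanoyl}-1,3-oxazolidin-2-one F5.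
- LiBH4 (THF, 0 °C) removes the auxiliary to give (1R,2S)-1-[4-(benzyloxy)-3-methoxyphenyl]-2-[5-bromo-3-methoxy-2-(prop-2-enyloxy)phenyl]propane-1,3-diol F6.
- TBSCl/imidazole at 0 °C silylates the primary hydroxyl to give (1R,2S)-1-[4-(benzyloxy)-3-methoxyphenyl]-2-[5-bromo-3-methoxy-2-(prop-2-enyloxy)phenyl]-3-[(tert-butyldimethylsilyl)oxy]propan-1-ol F7.
- Pd(PPh3)4 and morpholine remove the allyl group to give 2-[(1R,2S)-1-[4-(benzyloxy)-3-methoxyphenyl]-3-[(tert-butyldimethylsilyl)oxy]-1-hydroxypropan-2-yl]-4-bromo-6-methoxyphenol F8.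
- Mitsunobu cyclisation (PPh3, DIAD, THF) with inversion at the benzylic carbinol turns the syn relationship into the 2,3-cis ring of 9.

Step 15. What may go wrong: incomplete discrimination between primary and benzylic hydroxyls in the sulfonylation, or ether formation between the two primary positions before the second sulfonylation, giving a 3,4-disubstituted tetrahydrofuran instead of the bicycle; ionisation of a benzylic sulfonate would also put the C2/C6 configuration at risk. The fallback avoids the tetraol altogether and uses the known lactol reduction. It sets out from bis-lactone 25. i-Bu2AlH (CH2Cl2, −78 °C) should give the bis-lactol (1S,2S,5S,6S)-2-Ar1-6-Ar2-3,7-dioxabicyclo[3.3.0]octane-4,8-diol F9 (anomeric mixture). Et3SiH and BF3·OEt2 (CH2Cl2, −78 → −20 °C) then remove both anomeric hydroxyls by ionic hydrogenation through the oxocarbenium ions, and the route is rejoined at 28. The mixture is kept cold to limit Lewis-acid ionisation of the benzylic ethers; loss of the silyl group at this point would be harmless, since step 16 removes it anyway.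

Further compounds
F1 | step 5 | 5-bromo-1-iodo-3-methoxy-2-(prop-2-enyloxy)benzene | C=CCOc1c(I)cc(Br)cc1OC
F2 | step 5 | methyl 2-[5-bromo-3-methoxy-2-(prop-2-enyloxy)phenyl]acetate | COC(=O)Cc1cc(Br)cc(OC)c1OCC=C
F3 | step 5 | 2-[5-bromo-3-methoxy-2-(prop-2-enyloxy)phenyl]acetic acid | OC(=O)Cc1cc(Br)cc(OC)c1OCC=C
F4 | step 5 | (4R)-4-benzyl-3-{2-[5-bromo-3-methoxy-2-(prop-2-enyloxy)phenyl]acetyl}-1,3-oxazolidin-2-one | C=CCOc1c(CC(=O)N2[C@H](Cc3ccccc3)COC2=O)cc(Br)cc1OC
F5 | step 5 | (4R)-4-benzyl-3-{(2R,3R)-3-[4-(benzyloxy)-3-methoxyphenyl]-2-[5-bromo-3-methoxy-2-(prop-2-enyloxy)phenyl]-3-hydroxypropanoyl}-1,3-oxazolidin-2-one | COc1cc([C@H](O)[C@H](C(=O)N2[C@H](Cc3ccccc3)COC2=O)c2cc(Br)cc(OC)c2OCC=C)ccc1OCc1ccccc1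
F6 | step 5 | (1R,2S)-1-[4-(benzyloxy)-3-methoxyphenyl]-2-[5-bromo-3-methoxy-2-(prop-2-enyloxy)phenyl]propane-1,3-diol | COc1cc([C@H](O)[C@H](CO)c2cc(Br)cc(OC)c2OCC=C)ccc1OCc1ccccc1
F7 | step 5 | (1R,2S)-1-[4-(benzyloxy)-3-methoxyphenyl]-2-[5-bromo-3-methoxy-2-(prop-2-enyloxy)phenyl]-3-[(tert-butyldimethylsilyl)oxy]propan-1-ol | COc1cc([C@H](O)[C@H](CO[Si](C)(C)C(C)(C)C)c2cc(Br)cc(OC)c2OCC=C)ccc1OCc1ccccc1
F8 | step 5 | 2-[(1R,2S)-1-[4-(benzyloxy)-3-methoxyphenyl]-3-[(tert-butyldimethylsilyl)oxy]-1-hydroxypropan-2-yl]-4-bromo-6-methoxyphenol | COc1cc([C@H](O)[C@H](CO[Si](C)(C)C(C)(C)C)c2cc(Br)cc(OC)c2O)ccc1OCc1ccccc1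
F9 | step 15 | (1S,2S,5S,6S)-2-Ar1-6-Ar2-3,7-dioxabicyclo[3.3.0]octane-4,8-diol (bis-lactol of 25; anomeric mixture) | COc1cc([C@H]2Oc3c(OC)cc([C@H]4OC(O)[C@H]5[C@@H]4C(O)O[C@@H]5c4cc(OC)c(OCc5ccccc5)c(OC)c4)cc3[C@H]2CO[Si](C)(C)C(C)(C)C)ccc1OCc1ccccc1
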